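## Structural features

The target is a flavone: a benzene ring A fused to a 4-pyranone ring C (4H-chromen-4-one), with the phenyl ring B attached at C2 through a single C2–C1' bond. It has no stereocentre, so no relationship between neighbouring stereogenic atoms has to be set or kept. Ring A is pentasubstituted, with a hydroxyl at C5 (hydrogen-bonded to the C4 carbonyl), methoxy groups at C7 and C8 and its only hydrogen at C6, while ring B has methoxy groups at C2' and C3' and a hydroxyl at C4'. The fragile elements are the two free phenols on electron-rich rings, the pyranone (opened by hydroxide), the vicinal methyl ethers (cleaved by strong Lewis acids) and the 5-hydroxy-7,8-dioxygenated pattern itself, which hot strong acid can transpose to the 5,6,7-pattern by ring opening and reclosure (Wessely–Moser rearrangement). The real difficulty is regiochemical: both carbons that flank C4a (C5 and C8a) carry oxygen, the synthesis must decide which becomes O1, and two hydroxyls must be told apart from four methoxy groups. The key step uses the fact that C8a is ortho to C4a and so to the C4 carbonyl: a fluorine on C8a makes the C8a=C4a–C4=O unit a vinylogous acyl fluoride that the enol oxygen of a C2–C3–C4 diketone reaches through a six-membered transition state, which ties O1 to the carbon next to the C8 methoxy group while O5 stays capped. In the fluorinated ring A building block the formyl-bearing carbon maps onto C5, the carbon between it and the fluorinated carbon onto C4a, the fluorinated carbon onto C8a and the two methoxy-bearing carbons onto C8 and C7, so the fluorine ends up exactly where O1 has to enter.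

## Logic of the disconnections

13 to 12: the two O–CH2 acetal bonds on O5 and O4' are cut. Both phenols have to be masked through the base-mediated steps, and using the same acetal on both means one mild acid treatment frees them together. Compared with a benzyl ether on ring B, this saves a step and never exposes the C2=C3 bond to hydrogenation. The demand is an acid mild enough to leave the pyranone and the four methyl ethers untouched and to stay far from conditions that transpose ring A.

12 to 11: the O1–C8a bond is cut. This opens ring C to an acyclic 1,3-diketone and places the regiochemical decision in the position of one fluorine atom. The demand is that a delocalised enolate oxygen displaces fluoride from an electron-rich ring, which calls for a dry carbonate base, a dipolar aprotic solvent and heat.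

11 to 6 and 9: the C2–C3 bond is cut. C3 is the methyl carbon of 6 and C2 the ester carbon of 9, so the molecule falls into two arenes of similar size and the route becomes convergent. The demand is a crossed Claisen condensation on a non-enolisable but deactivated ester, with more than two equivalents of base and a temperature low enough to leave the carbon–fluorine bond alone.

6 to 4 (through 5): the C4a–C4 aryl–acyl bond is cut. The hydrogen of 4 that lies between fluorine and the acetal oxygen is the most acidic on the ring, and the acetal that protects O5 also directs the metalation, so no extra group is needed. The demand is site-selective deprotonation, cold handling of 5 (on warming it can eliminate fluoride to an aryne) and an acetyl donor that stops at the ketone.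

4 to 3 to 1: the O–CH2 bond is cut, then the C5–O bond is traced back to the C–CHO bond of 1. This reaches a purchasable arene in which fluorine and both methoxy groups already stand in the required relation. The demand is that aryl migration beats hydride migration in the peracid step.

9 to 8 to 7: the two O–CH3 bonds are cut, then the O–CH2 bond at O4. In 7 the carboxyl carbon and all three oxygens of ring B are already in place, so no position has to be chosen by electrophilic substitution. A ring B phenol lacking the carboxyl carbon would offer two similarly activated positions and was set aside for that reason. The demand is monoalkylation at O4 in preference to O3 and O2.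

## Other disconnections considered

Alternative 1: The cut is threefold: O1–C8a, C4a–C4 and O1–C2. Ring A would enter as the aryne 3,4-dimethoxy-6-[(4-methylbenzenesulfonyl)oxy]-1,2-didehydrobenzene A4, released by CsF from 2,3-dimethoxy-5-[(4-methylbenzenesulfonyl)oxy]-6-(trimethylsilyl)phenyl trifluoromethanesulfonate A2. Ring B with C2, C3 and C4 would enter as 3-[4-(benzyloxy)-2,3-dimethoxyphenyl]prop-2-ynoic acid A3. In the forward step the carboxylate oxygen of A3 would add to C8a of A4, the aryl anion at C4a would take the acyl carbon (net insertion into the C–O bond), and the phenoxide so formed would close 6-endo-dig onto the alkyne to give 2-[4-(benzyloxy)-2,3-dimethoxyphenyl]-7,8-dimethoxy-4-oxo-4H-chromen-5-yl 4-methylbenzenesulfonate A1.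

In its favour, three bonds and ring C would form in one flask under nearly neutral fluoride conditions, and A3 is a simple fragment.

Against it:
- Each aryne carbon of A4 has an oxygen-bearing neighbour (the C8 methoxy group and the C5 sulfonate), so the site of carboxylate attack rests only on the modest inductive difference between the two. Attack at C4a would transpose the ring A pattern.
- A2 is a hexasubstituted benzene that needs its own multistep synthesis.
- 5-exo-dig closure could compete with the 6-endo-dig mode.
- The end game from A1 needs two deprotections (sulfonate cleavage and hydrogenolysis) to reach 13.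

In comparison:
- On bond economy and convergence of the key step this alternative is better than the chosen plan (three bonds against one).
- On structural certainty the chosen plan is better, because the fluorine in 11 and the capped O5 leave only one possible closure, whereas the pattern of A1 depends on the direction of addition to A4.
- Mechanistically both rely on oxygen attack at C8a, through a strained triple bond here and through addition–elimination there.
- On step economy the alternative is at best equal and probably longer once A2 is counted.

Alternative 2: The cut is C4a–C5 (and, one step earlier, C8–C8a), so that C5 to C8 of ring A come from a four-membered ring while rings C and B are already in place. Heating rac-4-{6-[4-(benzyloxy)-2,3-dimethoxyphenyl]-4-oxo-4H-pyran-2-yl}-3,4-dimethoxycyclobut-2-en-1-one A6 would open the four-membered ring electrocyclically to the vinylketene (3Z)-4-{6-[4-(benzyloxy)-2,3-dimethoxyphenyl]-4-oxo-4H-pyran-2-yl}-3,4-dimethoxybuta-1,3-dien-1-one A7, with the methoxy group turning outward. Six-electron closure of A7 onto pyranone C3, followed by enolisation, would give 2-[4-(benzyloxy)-2,3-dimethoxyphenyl]-5-hydroxy-7,8-dimethoxy-4H-chromen-4-one A5.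

In its favour:
- The ring A pattern is written into the cyclobutenone, and ring C exists beforehand, so the O1 question never arises.
- The key step needs no reagent, and A7 reacts on as it forms.
- The C5 hydroxyl would emerge free. On protecting-group count at C5 this alternative is better than the chosen plan, and the single hydrogenolysis from A5 to 13 equals its single final step.

Against it:
- A6 would have to be made by adding 2-[4-(benzyloxy)-2,3-dimethoxyphenyl]-4H-pyran-4-one A9, metallated at C6, to the ketone carbonyl of 3-methoxycyclobut-3-ene-1,2-dione A8 and methylating the tertiary alkoxide.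
- Metallated 4-pyranones are prone to ring opening, and A8 is not a stock reagent and would need its own preparation.
- The closure of A7 uses an electron-poor pyranone double bond as the two-electron partner, which is less well supported than closure onto arenes.

In comparison:
- On structure the two plans are equal, since both fix the regiochemistry by construction.
- On mechanism a pericyclic cascade stands against a polar substitution, and the cascade has more unknowns on this substrate.
- On step economy the alternative is not shorter, because A8, A9 and A6 each need dedicated steps.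

Alternative 3: The cut is C4a–C4, C4–C3 and O1–C2, with C4 supplied by carbon monoxide A13. 5-(Benzyloxy)-6-iodo-2,3-dimethoxyphenol A11, A13 and 1-(benzyloxy)-4-ethynyl-2,3-dimethoxybenzene A12 would combine under PdCl2(PPh3)2 and diethylamine. Zerovalent palladium would add to the carbon–iodine bond of A11, A13 would insert to give an acyl complex of divalent palladium, alkynyl transfer from A12 and reductive elimination would give the ynone, and the amine would promote 6-endo-dig closure of the phenol to 5-(benzyloxy)-2-[4-(benzyloxy)-2,3-dimethoxyphenyl]-7,8-dimethoxy-4H-chromen-4-one A10.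

In its favour:
- This is the most convergent plan: ring C and three bonds form in one catalytic step.
- O1 is fixed by which oxygen of A11 is free.
- A12 is a simple terminal alkyne.
- One hydrogenolysis would take A10 to 13.

Against it:
- The iodinated carbon of A11 sits between two oxygen substituents on an electron-rich ring, so oxidative addition should be slow.
- Direct coupling of A11 with A12 without uptake of A13, and 5-exo-dig closure, are competing pathways.
- Making A11 requires iodination at the hindered ortho position of a phenol whose para position is also open, which needs a directed method.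
- The last step hydrogenates A10 in the presence of the C2=C3 bond.

In comparison:
- On regiochemical security the two plans are equal.
- On step economy this alternative is potentially better than the chosen plan if A11 can be reached in a few steps.
- On mechanism its risk is chemoselectivity among catalytic pathways and the handling of a toxic gas, whereas the chosen plan risks only a slow but unambiguous ring closure.

Key step: step 7

Assumption: 1 and 7 are taken as purchasable compounds, and 11 is written as the diketo form although its chelated enol should predominate.

## Route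

Step 1
Reactants: 1 3-fluoro-4,5-dimethoxybenzaldehyde
Product: 3 3-fluoro-4,5-dimethoxyphenol, via 3-fluoro-4,5-dimethoxyphenyl formate 2 (not isolated)
Conditions: mCPBA, CH2Cl2, 0 °C to rt; aq. NaHCO3 wash; then K2CO3 (cat.), MeOH, rt
Reagents that add atoms: mCPBA (3-chloroperoxybenzoic acid), OOC(=O)c1cccc(Cl)c1
Why: Dakin-type Baeyer–Villiger oxidation; in the Criegee adduct the aryl group, made electron-rich by the para methoxy group, should migrate in preference to hydride to give formate 2, which mild methanolysis converts into the phenol.

Step 2
Reactants: 3 3-fluoro-4,5-dimethoxyphenol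
Product: 4 1-fluoro-2,3-dimethoxy-5-(methoxymethoxy)benzene
Conditions: MOMCl, i-Pr2NEt, CH2Cl2, 0 °C to rt
Reagents that add atoms: chloromethyl methyl ether (MOMCl), COCCl
Why: Williamson-type O-alkylation of the phenoxide gives the MOM acetal, which protects the future O5 and serves as the directing group for step 3.

Step 3
Reactants: 4 1-fluoro-2,3-dimethoxy-5-(methoxymethoxy)benzene
Product: 6 1-[2-fluoro-3,4-dimethoxy-6-(methoxymethoxy)phenyl]ethan-1-one, via [2-fluoro-3,4-dimethoxy-6-(methoxymethoxy)phenyl]lithium 5 (not isolated)
Conditions: n-BuLi, THF, −78 °C; then MeC(O)N(OMe)Me, −78 to −50 °C; aq. NH4Cl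
Reagents that add atoms: N-methoxy-N-methylacetamide, CC(=O)N(C)OC
Why: Directed ortho-metalation should take place at the hydrogen flanked by fluorine (inductive acidification) and the MOM oxygen (coordination); the other site next to the acetal is less acidic and is shielded by the methyl of the in-plane C3 methoxy group. Acylation with the Weinreb amide is a nucleophilic acyl substitution that stops at the ketone, and the temperature is kept low so that 5 does not lose LiF.

Step 4
Reactants: 7 methyl 2,3,4-trihydroxybenzoate
Product: 8 methyl 2,3-dihydroxy-4-(methoxymethoxy)benzoate
Conditions: MOMCl (1.05 equiv), i-Pr2NEt (1.1 equiv), THF, −10 to 0 °C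
Reagents that add atoms: chloromethyl methyl ether (MOMCl), COCCl
Why: Site-selective Williamson-type O-alkylation; the C4 hydroxyl is para to the ester and the most acidic, the C2 hydroxyl is locked in a hydrogen bond to the ester carbonyl and the C3 hydroxyl is flanked on both sides, so one equivalent of amine base should ionise and alkylate O4 only.

Step 5
Reactants: 8 methyl 2,3-dihydroxy-4-(methoxymethoxy)benzoate
Product: 9 methyl 2,3-dimethoxy-4-(methoxymethoxy)benzoate
Conditions: MeI, K2CO3, DMF, 40 °C
Reagents that add atoms: iodomethane, CI
Why: Exhaustive Williamson O-methylation of the two remaining phenols; the chelated C2 hydroxyl needs DMF and gentle warming, and the MOM ether and the ester are inert to anhydrous carbonate.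

Step 6
Reactants: 6 1-[2-fluoro-3,4-dimethoxy-6-(methoxymethoxy)phenyl]ethan-1-one; 9 methyl 2,3-dimethoxy-4-(methoxymethoxy)benzoate
Product: 11 1-[2-fluoro-3,4-dimethoxy-6-(methoxymethoxy)phenyl]-3-[2,3-dimethoxy-4-(methoxymethoxy)phenyl]propane-1,3-dione, via lithium 1-[2-fluoro-3,4-dimethoxy-6-(methoxymethoxy)phenyl]ethen-1-olate 10 (not isolated)
Conditions: LiN(SiMe3)2 (2.5 equiv), THF, −78 °C; then 9, −78 °C to rt (45 °C if needed); aq. NH4Cl
Reagents that add atoms: none
Why: Crossed Claisen condensation of a methyl ketone enolate with a non-enolisable aryl ester; deprotonation of the product diketone by the excess base drives the equilibrium, and the lithium counter-ion and moderate temperature should leave the carbon–fluorine bond untouched.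

Step 7
Reactants: 11 1-[2-fluoro-3,4-dimethoxy-6-(methoxymethoxy)phenyl]-3-[2,3-dimethoxy-4-(methoxymethoxy)phenyl]propane-1,3-dione
Product: 12 2-[2,3-dimethoxy-4-(methoxymethoxy)phenyl]-7,8-dimethoxy-5-(methoxymethoxy)-4H-chromen-4-one
Conditions: K2CO3, dry DMF, 100 °C, N2
Reagents that add atoms: none
Why: K2CO3 deprotonates the 1,3-diketone, and the enolate oxygen on the carbon that bears ring B adds to C8a, the β-carbon of the C8a=C4a–C4=O unit, to give a Meisenheimer-type anion with its charge on the C4 carbonyl oxygen, C6 and C8; loss of fluoride then restores the arene (addition–elimination). The closest known reaction type is the base-mediated intramolecular O-arylation of 1-(2-halogenoaryl)-1,3-diketones to flavones, with the closure of 2-fluoro-2'-hydroxybenzophenones to xanthones as a relative. Ring C closes as a six-membered ring by attack on a trigonal carbon, 6-endo-trig with respect to the C8a=C4a bond conjugated to the carbonyl (an intramolecular oxa-Michael addition–elimination), which Baldwin's rules allow. No stereocentre is formed. O-arylation must win over C-arylation, and it should, because attack through C3 or through the oxygen on C4 would require a four-membered ring. Closure must occur at C8a and not at C5, and the substrate secures this because only C8a carries a leaving group and O5 is capped as its MOM ether, so the 5,6,7-isomer cannot arise. The oxygens at C5 and C7 are meta to C8a and sit at nodal positions of the anionic intermediate, the C8 methoxy group is expected to be twisted out of conjugation and to help inductively, and fluoride is the best leaving group when addition is rate-limiting, so the three alkoxy groups should cost heat but not feasibility. Dry conditions are used to suppress retro-Claisen cleavage of the diketone.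

Step 8
Reactants: 12 2-[2,3-dimethoxy-4-(methoxymethoxy)phenyl]-7,8-dimethoxy-5-(methoxymethoxy)-4H-chromen-4-one
Product: 13 5-hydroxy-2-(4-hydroxy-2,3-dimethoxyphenyl)-7,8-dimethoxy-4H-chromen-4-one (5,4'-dihydroxy-7,8,2',3'-tetramethoxyflavone)
Conditions: HCl (2 M in MeOH), THF, 45 °C
Reagents that add atoms: none
Why: Acid-catalysed acetal exchange removes both MOM groups in one operation, the C5 ether being assisted by the neighbouring carbonyl; methyl ethers and the pyranone are stable to dilute methanolic HCl, and these conditions are far milder than those that cause Wessely–Moser isomerisation.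

## Compound list

1 | 3-fluoro-4,5-dimethoxybenzaldehyde | COc1cc(C=O)cc(F)c1OC | starting material
2 | 3-fluoro-4,5-dimethoxyphenyl formate | O=COc1cc(F)c(OC)c(OC)c1 | intermediate
3 | 3-fluoro-4,5-dimethoxyphenol | Oc1cc(F)c(OC)c(OC)c1 | intermediate
4 | 1-fluoro-2,3-dimethoxy-5-(methoxymethoxy)benzene | COCOc1cc(F)c(OC)c(OC)c1 | intermediate
5 | [2-fluoro-3,4-dimethoxy-6-(methoxymethoxy)phenyl]lithium | [Li]c1c(F)c(OC)c(OC)cc1OCOC | intermediate
6 | 1-[2-fluoro-3,4-dimethoxy-6-(methoxymethoxy)phenyl]ethan-1-one | CC(=O)c1c(F)c(OC)c(OC)cc1OCOC | intermediate
7 | methyl 2,3,4-trihydroxybenzoate | COC(=O)c1ccc(O)c(O)c1O | starting material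
8 | methyl 2,3-dihydroxy-4-(methoxymethoxy)benzoate | COCOc1ccc(C(=O)OC)c(O)c1O | intermediate
9 | methyl 2,3-dimethoxy-4-(methoxymethoxy)benzoate | COCOc1ccc(C(=O)OC)c(OC)c1OC | intermediate
10 | lithium 1-[2-fluoro-3,4-dimethoxy-6-(methoxymethoxy)phenyl]ethen-1-olate | [Li]OC(=C)c1c(F)c(OC)c(OC)cc1OCOC | intermediate
11 | 1-[2-fluoro-3,4-dimethoxy-6-(methoxymethoxy)phenyl]-3-[2,3-dimethoxy-4-(methoxymethoxy)phenyl]propane-1,3-dione | COCOc1cc(OC)c(OC)c(F)c1C(=O)CC(=O)c1ccc(OCOC)c(OC)c1OC | intermediate
12 | 2-[2,3-dimethoxy-4-(methoxymethoxy)phenyl]-7,8-dimethoxy-5-(methoxymethoxy)-4H-chromen-4-one | COCOc1cc(OC)c(OC)c2oc(-c3ccc(OCOC)c(OC)c3OC)cc(=O)c12 | intermediate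
13 | 5-hydroxy-2-(4-hydroxy-2,3-dimethoxyphenyl)-7,8-dimethoxy-4H-chromen-4-one | COc1cc(O)c2c(=O)cc(-c3ccc(O)c(OC)c3OC)oc2c1OC | target

Total step count: 8
Longest linear sequence: 6 steps (steps 1, 2, 3, 6, 7 and 8)

## Least certain steps

Step 7 (key step). The most likely failure is that the enolate oxygen adds too slowly to the electron-rich, doubly ortho-substituted C8a, all the more so because the fully ionised diketone is a weaker activating group than a neutral ketone. Cleavage of the diketone by traces of hydroxide (retro-Claisen), or substitution of fluoride by dimethylamine released from hot DMF, could then overtake ring closure. The fallback sets out from 6 and forms the O–C8a bond first, between molecules, on the ketone. In aqueous DMSO the acetyl group stays largely un-ionised and so keeps its full activating power. KOH in DMSO–H2O at 90 °C should displace fluoride to give 1-[2-hydroxy-3,4-dimethoxy-6-(methoxymethoxy)phenyl]ethan-1-one F1. Its dianion (NaH, THF, 65 °C) would be condensed with 9 to give 1-[2-hydroxy-3,4-dimethoxy-6-(methoxymethoxy)phenyl]-3-[2,3-dimethoxy-4-(methoxymethoxy)phenyl]propane-1,3-dione F2. F2 would then be cyclodehydrated without acid (DBU, pyridine, 90 °C): the phenol adds to the ring B carbonyl and water leaves by an E1cB path, so ring C closes at O1–C2 while O5 remains capped. This comes back to the route at 12.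

Step 3. Deprotonation may occur in part at the other position next to the MOM ether, the aryllithium may lose LiF if the mixture warms before acyl transfer is complete, and the hindered aryllithium may deprotonate the acetyl donor instead of adding to it. The fallback sets out from 4 and fixes the metalation site with a halogen. NBS in MeCN at 0 °C should brominate para to the C3 methoxy group, which is the carbon between fluorine and the MOM ether, to give 2-bromo-3-fluoro-4,5-dimethoxy-1-(methoxymethoxy)benzene F3. Bromine–lithium exchange (n-BuLi, THF, −78 °C) is much faster than deprotonation and would generate the organolithium at that carbon only. This comes back to the route at 5.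

Step 4. The chloromethyl ether is a fast and poorly discriminating electrophile, so alkylation may spread to O3 or run on to the bis-ether. The fallback sets out from 7 and no longer asks MOMCl to select a site. Benzyl bromide with NaHCO3 and catalytic NaI in DMF at 40 °C, a base that ionises only the para hydroxyl, should give methyl 4-(benzyloxy)-2,3-dihydroxybenzoate F4. MeI and K2CO3 in DMF would give methyl 4-(benzyloxy)-2,3-dimethoxybenzoate F5. Hydrogenolysis (H2, Pd/C, EtOAc) would give methyl 4-hydroxy-2,3-dimethoxybenzoate F6, whose single free hydroxyl is then converted into the MOM ether (MOMCl, i-Pr2NEt, CH2Cl2). This comes back to the route at 9 and bypasses 8.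

Step 6. The ester is deactivated by its para alkoxy group and shielded by the ortho methoxy group, so acyl transfer to the enolate may stall. Proton exchange and self-condensation of the ketone would then take over, and forcing the reaction with heat risks uncontrolled loss of fluoride. The fallback sets out from 9 and replaces acyl substitution by aldol addition followed by oxidation. LiAlH4 in THF at 0 °C would give [2,3-dimethoxy-4-(methoxymethoxy)phenyl]methanol F7, and MnO2 in CH2Cl2 would give 2,3-dimethoxy-4-(methoxymethoxy)benzaldehyde F8. Addition of enolate 10 (made from 6 as in step 6, THF, −78 °C) to F8 should give rac-1-[2-fluoro-3,4-dimethoxy-6-(methoxymethoxy)phenyl]-3-hydroxy-3-[2,3-dimethoxy-4-(methoxymethoxy)phenyl]propan-1-one F9. Its carbinol stereocentre is of no consequence, because Dess–Martin periodinane in CH2Cl2 oxidises it to the diketone. This comes back to the route at 11.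

Further compounds
F1 | step 7 | 1-[2-hydroxy-3,4-dimethoxy-6-(methoxymethoxy)phenyl]ethan-1-one | CC(=O)c1c(O)c(OC)c(OC)cc1OCOC
F2 | step 7 | 1-[2-hydroxy-3,4-dimethoxy-6-(methoxymethoxy)phenyl]-3-[2,3-dimethoxy-4-(methoxymethoxy)phenyl]propane-1,3-dione | COCOc1cc(OC)c(OC)c(O)c1C(=O)CC(=O)c1ccc(OCOC)c(OC)c1OC
F3 | step 3 | 2-bromo-3-fluoro-4,5-dimethoxy-1-(methoxymethoxy)benzene | COCOc1cc(OC)c(OC)c(F)c1Br
F4 | step 4 | methyl 4-(benzyloxy)-2,3-dihydroxybenzoate | COC(=O)c1ccc(OCc2ccccc2)c(O)c1O
F5 | step 4 | methyl 4-(benzyloxy)-2,3-dimethoxybenzoate | COC(=O)c1ccc(OCc2ccccc2)c(OC)c1OC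
F6 | step 4 | methyl 4-hydroxy-2,3-dimethoxybenzoate | COC(=O)c1ccc(O)c(OC)c1OC
F7 | step 6 | [2,3-dimethoxy-4-(methoxymethoxy)phenyl]methanol | COCOc1ccc(CO)c(OC)c1OC
F8 | step 6 | 2,3-dimethoxy-4-(methoxymethoxy)benzaldehyde | COCOc1ccc(C=O)c(OC)c1OC
F9 | step 6 | rac-1-[2-fluoro-3,4-dimethoxy-6-(methoxymethoxy)phenyl]-3-hydroxy-3-[2,3-dimethoxy-4-(methoxymethoxy)phenyl]propan-1-one | COCOc1cc(OC)c(OC)c(F)c1C(=O)CC(O)c1ccc(OCOC)c(OC)c1OC
A1 | alternative 1 | 2-[4-(benzyloxy)-2,3-dimethoxyphenyl]-7,8-dimethoxy-4-oxo-4H-chromen-5-yl 4-methylbenzenesulfonate | COc1cc(OS(=O)(=O)c2ccc(C)cc2)c2c(=O)cc(-c3ccc(OCc4ccccc4)c(OC)c3OC)oc2c1OC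
A2 | alternative 1 | 2,3-dimethoxy-5-[(4-methylbenzenesulfonyl)oxy]-6-(trimethylsilyl)phenyl trifluoromethanesulfonate | COc1cc(OS(=O)(=O)c2ccc(C)cc2)c([Si](C)(C)C)c(OS(=O)(=O)C(F)(F)F)c1OC
A3 | alternative 1 | 3-[4-(benzyloxy)-2,3-dimethoxyphenyl]prop-2-ynoic acid | OC(=O)C#Cc1ccc(OCc2ccccc2)c(OC)c1OC
A4 | alternative 1 | 3,4-dimethoxy-6-[(4-methylbenzenesulfonyl)oxy]-1,2-didehydrobenzene | COC1=C(OC)C#CC(OS(=O)(=O)c2ccc(C)cc2)=C1
A5 | alternative 2 | 2-[4-(benzyloxy)-2,3-dimethoxyphenyl]-5-hydroxy-7,8-dimethoxy-4H-chromen-4-one | COc1cc(O)c2c(=O)cc(-c3ccc(OCc4ccccc4)c(OC)c3OC)oc2c1OC
A6 | alternative 2 | rac-4-{6-[4-(benzyloxy)-2,3-dimethoxyphenyl]-4-oxo-4H-pyran-2-yl}-3,4-dimethoxycyclobut-2-en-1-one | COC1=CC(=O)C1(OC)c1cc(=O)cc(-c2ccc(OCc3ccccc3)c(OC)c2OC)o1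
A7 | alternative 2 | (3Z)-4-{6-[4-(benzyloxy)-2,3-dimethoxyphenyl]-4-oxo-4H-pyran-2-yl}-3,4-dimethoxybuta-1,3-dien-1-one | O=C=C/C(OC)=C(/OC)c1cc(=O)cc(-c2ccc(OCc3ccccc3)c(OC)c2OC)o1
A8 | alternative 2 | 3-methoxycyclobut-3-ene-1,2-dione | COC1=CC(=O)C1=O
A9 | alternative 2 | 2-[4-(benzyloxy)-2,3-dimethoxyphenyl]-4H-pyran-4-one | O=c1ccoc(-c2ccc(OCc3ccccc3)c(OC)c2OC)c1
A10 | alternative 3 | 5-(benzyloxy)-2-[4-(benzyloxy)-2,3-dimethoxyphenyl]-7,8-dimethoxy-4H-chromen-4-one | COc1cc(OCc2ccccc2)c2c(=O)cc(-c3ccc(OCc4ccccc4)c(OC)c3OC)oc2c1OC
A11 | alternative 3 | 5-(benzyloxy)-6-iodo-2,3-dimethoxyphenol | COc1cc(OCc2ccccc2)c(I)c(O)c1OC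
A12 | alternative 3 | 1-(benzyloxy)-4-ethynyl-2,3-dimethoxybenzene | C#Cc1ccc(OCc2ccccc2)c(OC)c1OC
A13 | alternative 3 | carbon monoxide | [C-]#[O+]
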